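**Plan**

- Retrosynthesis: O1–C2 is cut first (oxa-Michael), then C4–C3 and C4a–C4 (tigloyl unit back to a formyl group and a butenyl metal), then the benzene ring at C8a–C4a and C5–C6 (with C8–C8a re-formed), and last the cyclobutenone at two ring bonds into a ketene and a siloxyalkyne.
- What makes this possible: the benzene ring carries three oxygens (C5, C7, C8a) alternating with three carbon substituents (C4a, C6, C8), and C8 with its benzylic stereocentre is one CH2–CO arm of a 3-propylglutarate, so the ring maps onto one ketene and two ynol ethers.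
- Forward: desymmetrised half-ester → acid chloride → ketene [2+2] with the prenyl siloxyalkyne (four-membered ring) → benzannulation with (triisopropylsiloxy)ethyne (benzene ring, only C8a–OH free).
- Then C4a formylation, tigloyl ketone, pyranone ring by oxa-Michael closure onto C8a–OH, C3 equilibration, desilylation.
- Stereochemistry: side-chain centre from alkaloid-catalysed anhydride methanolysis; C2 from quinidine-catalysed ring closure; C3 by thermodynamic equilibration to trans.

Key step: step 6

Assumption: the sense of induction is taken from the closest analogues, (DHQ)2AQN giving the (R)-half-ester from a 3-alkylglutaric anhydride and quinidine giving the (2S)-chromanone from an o-tigloylphenol; should either sense be opposite, the pseudoenantiomer is used in that step.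

**Route**

Step 1
Reactants: 1 3-propylglutaric anhydride
Product: 2 (3R)-3-(2-methoxy-2-oxoethyl)hexanoic acid
Conditions: (DHQ)2AQN (10–20 mol%), MeOH (10 equiv), Et2O, −40 °C
Reagents that add atoms: methanol, CO
Why: Desymmetrisation of the prochiral anhydride by cinchona-alkaloid-catalysed (general-base) methanolysis: the catalyst distinguishes the two enantiotopic carbonyls and so sets the lone side-chain stereocentre (R in 2, the same centre that is S in the target after the CIP change), and the optical purity can be raised by crystallisation of an amine salt if required.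

Step 2
Reactants: 2 (3R)-3-(2-methoxy-2-oxoethyl)hexanoic acid
Product: 3 methyl (3S)-3-(2-chloro-2-oxoethyl)hexanoate
Conditions: (COCl)2, DMF (cat.), CH2Cl2, 0 °C → rt; used crude
Reagents that add atoms: oxalyl chloride, O=C(Cl)C(Cl)=O
Why: Standard acid chloride formation through the Vilsmeier-type chloroiminium catalyst; the stereocentre is β to both carbonyls and untouched, and 3 is made cold and used at once so that the degenerate ester/acyl chloride interchange known for glutarate half-ester chlorides cannot erode it.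

Step 3
Reactants: 4 ethyl 4-methylpent-3-enoate; 5 triisopropylsilyl trifluoromethanesulfonate
Product: 8 triisopropyl[(5-methylhex-4-en-1-yn-1-yl)oxy]silane, via lithium dibromoenolate 6 (not isolated), via lithium ynolate 7 (not isolated)
Conditions: CH2Br2, lithium 2,2,6,6-tetramethylpiperidide, THF, −78 °C; 4; LiN(SiMe3)2, then n-BuLi, −78 °C → rt; 5, −78 → 0 °C
Reagents that add atoms: dibromomethane, BrCBr
Why: Kowalski ester homologation: LiCHBr2 adds to the ester carbonyl faster than it enolises it at −78 °C, the derived dibromoenolate 6 undergoes bromine–lithium exchange and carbenoid 1,2-shift to ynolate 7, and the bulky silyl triflate traps it on oxygen to give the ynol silyl ether; no stereocentre is involved.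

Step 4
Reactants: 3 methyl (3S)-3-(2-chloro-2-oxoethyl)hexanoate; 8 triisopropyl[(5-methylhex-4-en-1-yn-1-yl)oxy]silane
Product: 10 methyl (3S)-3-[3-(3-methylbut-2-en-1-yl)-4-oxo-2-(triisopropylsiloxy)cyclobut-2-en-1-yl]hexanoate, via aldoketene 9 (not isolated)
Conditions: Et3N, CH2Cl2, rt; 3 added over several hours to 8 (2 equiv)
Reagents that add atoms: none
Why: Dehydrochlorination gives aldoketene 9, which undergoes the known polar [2+2] cycloaddition of ketenes with siloxyalkynes (ketene carbonyl carbon to the prenyl-bearing carbon β to oxygen) to the 3-siloxycyclobutenone, slow addition into excess alkyne holding ketene dimerisation down; the ring CH forms as both epimers, which is without consequence because it becomes aromatic C8.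

Step 5
Reactants: 11 3-phenyl-1,2-oxazole; 5 triisopropylsilyl trifluoromethanesulfonate
Product: 13 (ethynyloxy)triisopropylsilane, via lithium ethynolate 12 (not isolated)
Conditions: LiN(i-Pr)2, THF, −78 °C; 5, −78 → 0 °C
Reagents that add atoms: none
Why: Lithiation at C5 of a 5-unsubstituted isoxazole triggers the known cycloreversion to a nitrile and a lithium ynolate, and the hard, bulky silyl triflate is expected to silylate ynolate 12 on oxygen as in established ynol silyl ether preparations; no stereocentre is involved.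

Step 6
Reactants: 10 methyl (3S)-3-[3-(3-methylbut-2-en-1-yl)-4-oxo-2-(triisopropylsiloxy)cyclobut-2-en-1-yl]hexanoate; 13 (ethynyloxy)triisopropylsilane
Product: 18 methyl (3S)-3-[2-hydroxy-5-(3-methylbut-2-en-1-yl)-4,6-bis(triisopropylsiloxy)phenyl]hexanoate, via vinylketene 14 (not isolated), via 4-vinylcyclobutenone 15 (not isolated), via dienylketene 16 (not isolated), via cyclohexadienone 17 (not isolated)
Conditions: 13 (2.5 equiv), toluene, 80 °C then 110 °C, sealed tube
Reagents that add atoms: none
Why: On heating, 10 opens by 4π-electrocyclic cleavage of the C8–C8a bond (side chain rotating outward) to vinylketene 14, whose carbonyl carbon is attacked by the unsubstituted, nucleophilic carbon of ynol ether 13 in a polar [2+2] cycloaddition that forms C8a–C4a and C5–C6 and gives 4-vinylcyclobutenone 15; a second 4π opening gives dienylketene 16, 6π-electrocyclisation gives cyclohexadienone 17 and a proton shift gives phenol 18. The closest known reaction type is the Danheiser benzannulation of cyclobutenones with siloxyalkynes to monosilylated resorcinols, and ring opening of 3-alkoxycyclobutenones at comparable temperatures is familiar from squarate-derived cyclobutenones. The single ring formed, the benzene ring, closes by thermal disrotatory 6π-electrocyclisation of the dienylketene (six-membered carbocycle, re-forming C8–C8a) and is driven by aromatisation. No stereocentre is created: the ring CH of 10, the quaternary carbon of 15 and the sp3 carbon of 17 all end as aromatic carbons, and the side-chain centre, which is never enolisable, is carried through as S. The only selectivity needed is regiochemical and the polarisation of both partners secures it: the electrophilic ketene carbon joins the alkyne CH (β to oxygen), which places the free hydroxyl at C8a, hydrogen at C4a and the two silyl ethers at C5 and C7, and the bulky i-Pr3Si groups should not migrate between meta oxygens. An excess of 13 compensates for its thermal loss.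

Step 7
Reactants: 18 methyl (3S)-3-[2-hydroxy-5-(3-methylbut-2-en-1-yl)-4,6-bis(triisopropylsiloxy)phenyl]hexanoate
Product: 20 methyl (3S)-3-[3-formyl-2-hydroxy-5-(3-methylbut-2-en-1-yl)-4,6-bis(triisopropylsiloxy)phenyl]hexanoate, via hydroxymethylphenol 19 (not isolated)
Conditions: MgCl2, Et3N, (CH2O)n, THF, 65 °C
Reagents that add atoms: paraformaldehyde (as formaldehyde), C=O
Why: Magnesium-phenoxide-directed ortho-formylation (Casnati–Skattebøl: chelated ortho-hydroxymethylation to 19, then Oppenauer-type hydride transfer to a second formaldehyde) can only strike C4a, the single free ring position and ortho to the only free hydroxyl, under conditions that spare aryl silyl ethers, ester and prenyl group; the reaction is stopped at full conversion to limit lactonisation of the phenol onto the ester.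

Step 8
Reactants: 20 methyl (3S)-3-[3-formyl-2-hydroxy-5-(3-methylbut-2-en-1-yl)-4,6-bis(triisopropylsiloxy)phenyl]hexanoate; 21 (E)-2-bromobut-2-ene
Product: 23 methyl (3S)-3-[2-hydroxy-3-[(2E)-2-methylbut-2-enoyl]-5-(3-methylbut-2-en-1-yl)-4,6-bis(triisopropylsiloxy)phenyl]hexanoate, via allylic alcohol 22 (not isolated)
Conditions: 21, t-BuLi, Et2O, −78 °C; MgBr2·OEt2; 20, THF, −78 → −40 °C; aq. NH4Cl; crude 22: MnO2, CH2Cl2, rt
Reagents that add atoms: none
Why: Bromine–lithium exchange proceeds with retention to the (E)-alkenyl metal, whose Grignard form adds to the chelated salicylaldehyde far faster than to the methyl ester at −78 °C (one equivalent is spent on the phenol), and the acid-labile benzylic allylic alcohol 22 is oxidised without purification by MnO2 (allylic alcohol oxidation) to the (E)-tigloyl ketone, so the transient carbinol centre is of no account.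

Step 9
Reactants: 23 methyl (3S)-3-[2-hydroxy-3-[(2E)-2-methylbut-2-enoyl]-5-(3-methylbut-2-en-1-yl)-4,6-bis(triisopropylsiloxy)phenyl]hexanoate
Product: 24 methyl (3S)-3-[(2S,3R)-2,3-dimethyl-6-(3-methylbut-2-en-1-yl)-4-oxo-5,7-bis(triisopropylsiloxy)-3,4-dihydro-2H-chromen-8-yl]hexanoate
Conditions: quinidine (20 mol%), PhCl, rt
Reagents that add atoms: none
Why: Cinchona-alkaloid-catalysed intramolecular oxa-Michael addition (6-endo-trig) of the kind established for o-tigloylphenols: the quinuclidine nitrogen activates the only free phenol (C8a–OH) while the catalyst hydroxyl binds the enone, so the catalyst chooses the enone face and sets C2 as S, kinetic protonation of the enol giving mainly the cis (3R) isomer; the silyl ether on C5 excludes closure in the other direction.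

Step 10
Reactants: 24 methyl (3S)-3-[(2S,3R)-2,3-dimethyl-6-(3-methylbut-2-en-1-yl)-4-oxo-5,7-bis(triisopropylsiloxy)-3,4-dihydro-2H-chromen-8-yl]hexanoate
Product: 25 methyl (3S)-3-[(2S,3S)-2,3-dimethyl-6-(3-methylbut-2-en-1-yl)-4-oxo-5,7-bis(triisopropylsiloxy)-3,4-dihydro-2H-chromen-8-yl]hexanoate
Conditions: MgI2, Et3N, CH2Cl2, 0 °C → rt
Reagents that add atoms: none
Why: Soft enolisation with MgI2/Et3N and reprotonation equilibrate the only enolisable centre, C3, to the thermodynamically preferred trans-diequatorial (2S,3S) isomer, while C2 is untouched provided β-elimination of the phenoxide (ring opening) is avoided by low temperature and short contact.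

Step 11
Reactants: 25 methyl (3S)-3-[(2S,3S)-2,3-dimethyl-6-(3-methylbut-2-en-1-yl)-4-oxo-5,7-bis(triisopropylsiloxy)-3,4-dihydro-2H-chromen-8-yl]hexanoate
Product: 26 methyl (3S)-3-[(2S,3S)-5,7-dihydroxy-2,3-dimethyl-6-(3-methylbut-2-en-1-yl)-4-oxo-3,4-dihydro-2H-chromen-8-yl]hexanoate
Conditions: Bu4NF, AcOH, THF, 0 °C
Reagents that add atoms: none
Why: Fluoride-mediated cleavage of both aryl silyl ethers under acetic acid buffering, mild enough that retro-oxa-Michael opening, C3 epimerisation, prenyl cyclisation and ester cleavage are not expected, gives the target with 5-OH hydrogen-bonded to the C4 ketone.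

**Compound list**

1 | 3-propylglutaric anhydride (4-propyloxane-2,6-dione) | CCCC1CC(=O)OC(=O)C1 | starting material
2 | (3R)-3-(2-methoxy-2-oxoethyl)hexanoic acid | CCC[C@@H](CC(=O)OC)CC(=O)O | intermediate
3 | methyl (3S)-3-(2-chloro-2-oxoethyl)hexanoate | CCC[C@@H](CC(=O)OC)CC(=O)Cl | intermediate
4 | ethyl 4-methylpent-3-enoate | CCOC(=O)CC=C(C)C | starting material
5 | triisopropylsilyl trifluoromethanesulfonate | CC(C)[Si](C(C)C)(C(C)C)OS(=O)(=O)C(F)(F)F | starting material
6 | lithium 1,1-dibromo-5-methylhexa-1,4-dien-2-olate | CC(C)=CCC([O-])=C(Br)Br.[Li+] | intermediate (not isolated)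
7 | lithium 5-methylhex-4-en-1-yn-1-olate | CC(C)=CCC#C[O-].[Li+] | intermediate (not isolated)
8 | triisopropyl[(5-methylhex-4-en-1-yn-1-yl)oxy]silane | CC(C)=CCC#CO[Si](C(C)C)(C(C)C)C(C)C | intermediate
9 | methyl (3S)-3-(2-oxoethenyl)hexanoate (aldoketene) | CCC[C@@H](CC(=O)OC)C=C=O | intermediate (not isolated)
10 | methyl (3S)-3-[3-(3-methylbut-2-en-1-yl)-4-oxo-2-(triisopropylsiloxy)cyclobut-2-en-1-yl]hexanoate (both epimers at the ring CH) | CCC[C@@H](CC(=O)OC)C1C(=O)C(CC=C(C)C)=C1O[Si](C(C)C)(C(C)C)C(C)C | intermediate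
11 | 3-phenyl-1,2-oxazole | c1ccc(cc1)-c1ccon1 | starting material
12 | lithium ethynolate | C#C[O-].[Li+] | intermediate (not isolated)
13 | (ethynyloxy)triisopropylsilane [(triisopropylsiloxy)ethyne] | C#CO[Si](C(C)C)(C(C)C)C(C)C | intermediate
14 | methyl (3S)-3-[(1Z)-3-(3-methylbut-2-en-1-yl)-4-oxo-2-(triisopropylsiloxy)buta-1,3-dien-1-yl]hexanoate (vinylketene) | CCC[C@@H](CC(=O)OC)/C=C(O[Si](C(C)C)(C(C)C)C(C)C)/C(CC=C(C)C)=C=O | intermediate (not isolated)
15 | methyl (3S)-3-[(Z)-2-[1-(3-methylbut-2-en-1-yl)-4-oxo-2-(triisopropylsiloxy)cyclobut-2-en-1-yl]-2-(triisopropylsiloxy)ethenyl]hexanoate (both epimers at the ring quaternary carbon) | CCC[C@@H](CC(=O)OC)/C=C(O[Si](C(C)C)(C(C)C)C(C)C)/C1(CC=C(C)C)C(=O)C=C1O[Si](C(C)C)(C(C)C)C(C)C | intermediate (not isolated)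
16 | methyl (3S)-3-[(1Z,3E)-3-(3-methylbut-2-en-1-yl)-6-oxo-2,4-bis(triisopropylsiloxy)hexa-1,3,5-trien-1-yl]hexanoate (dienylketene) | CCC[C@@H](CC(=O)OC)/C=C(O[Si](C(C)C)(C(C)C)C(C)C)/C(CC=C(C)C)=C(/O[Si](C(C)C)(C(C)C)C(C)C)C=C=O | intermediate (not isolated)
17 | methyl (3S)-3-[3-(3-methylbut-2-en-1-yl)-6-oxo-2,4-bis(triisopropylsiloxy)cyclohexa-2,4-dien-1-yl]hexanoate (both epimers at the ring sp3 carbon) | CCC[C@@H](CC(=O)OC)C1C(=O)C=C(O[Si](C(C)C)(C(C)C)C(C)C)C(CC=C(C)C)=C1O[Si](C(C)C)(C(C)C)C(C)C | intermediate (not isolated)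
18 | methyl (3S)-3-[2-hydroxy-5-(3-methylbut-2-en-1-yl)-4,6-bis(triisopropylsiloxy)phenyl]hexanoate | CCC[C@@H](CC(=O)OC)c1c(O)cc(O[Si](C(C)C)(C(C)C)C(C)C)c(CC=C(C)C)c1O[Si](C(C)C)(C(C)C)C(C)C | intermediate
19 | methyl (3S)-3-[2-hydroxy-3-(hydroxymethyl)-5-(3-methylbut-2-en-1-yl)-4,6-bis(triisopropylsiloxy)phenyl]hexanoate | CCC[C@@H](CC(=O)OC)c1c(O)c(CO)c(O[Si](C(C)C)(C(C)C)C(C)C)c(CC=C(C)C)c1O[Si](C(C)C)(C(C)C)C(C)C | intermediate (not isolated)
20 | methyl (3S)-3-[3-formyl-2-hydroxy-5-(3-methylbut-2-en-1-yl)-4,6-bis(triisopropylsiloxy)phenyl]hexanoate | CCC[C@@H](CC(=O)OC)c1c(O)c(C=O)c(O[Si](C(C)C)(C(C)C)C(C)C)c(CC=C(C)C)c1O[Si](C(C)C)(C(C)C)C(C)C | intermediate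
21 | (E)-2-bromobut-2-ene | C/C=C(\C)Br | starting material
22 | methyl (3S)-3-[2-hydroxy-3-[(2E)-1-hydroxy-2-methylbut-2-en-1-yl]-5-(3-methylbut-2-en-1-yl)-4,6-bis(triisopropylsiloxy)phenyl]hexanoate (both carbinol epimers) | CCC[C@@H](CC(=O)OC)c1c(O)c(C(O)/C(C)=C/C)c(O[Si](C(C)C)(C(C)C)C(C)C)c(CC=C(C)C)c1O[Si](C(C)C)(C(C)C)C(C)C | intermediate (not isolated)
23 | methyl (3S)-3-[2-hydroxy-3-[(2E)-2-methylbut-2-enoyl]-5-(3-methylbut-2-en-1-yl)-4,6-bis(triisopropylsiloxy)phenyl]hexanoate | CCC[C@@H](CC(=O)OC)c1c(O)c(C(=O)/C(C)=C/C)c(O[Si](C(C)C)(C(C)C)C(C)C)c(CC=C(C)C)c1O[Si](C(C)C)(C(C)C)C(C)C | intermediate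
24 | methyl (3S)-3-[(2S,3R)-2,3-dimethyl-6-(3-methylbut-2-en-1-yl)-4-oxo-5,7-bis(triisopropylsiloxy)-3,4-dihydro-2H-chromen-8-yl]hexanoate (cis) | CCC[C@@H](CC(=O)OC)c1c(O[Si](C(C)C)(C(C)C)C(C)C)c(CC=C(C)C)c(O[Si](C(C)C)(C(C)C)C(C)C)c2c1O[C@@H](C)[C@@H](C)C2=O | intermediate
25 | methyl (3S)-3-[(2S,3S)-2,3-dimethyl-6-(3-methylbut-2-en-1-yl)-4-oxo-5,7-bis(triisopropylsiloxy)-3,4-dihydro-2H-chromen-8-yl]hexanoate (trans) | CCC[C@@H](CC(=O)OC)c1c(O[Si](C(C)C)(C(C)C)C(C)C)c(CC=C(C)C)c(O[Si](C(C)C)(C(C)C)C(C)C)c2c1O[C@@H](C)[C@H](C)C2=O | intermediate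
26 | methyl (3S)-3-[(2S,3S)-5,7-dihydroxy-2,3-dimethyl-6-(3-methylbut-2-en-1-yl)-4-oxo-3,4-dihydro-2H-chromen-8-yl]hexanoate | CCC[C@@H](CC(=O)OC)c1c(O)c(CC=C(C)C)c(O)c2c1O[C@@H](C)[C@H](C)C2=O | target

**Step count and risks**

Total steps: 11. Longest linear sequence: 9 steps (1 → 2 → 3 → 10 → 18 → 20 → 23 → 24 → 25 → 26, that is steps 1, 2, 4, 6, 7, 8, 9, 10, 11); steps 3 and 5 are side branches.

Steps most likely to fail:

1. Step 6. The terminal siloxyalkyne may be lost by 1,3-silyl shift to the silylketene or by oligomerisation before the slowly generated vinylketene captures it, and the donor-stabilised cyclobutenone may open only at temperatures where that loss is fast. The fallback sets out from cyclobutenone 10 and uses an internal siloxyalkyne of the class already proven in this benzannulation, carrying C4 as a protected hydroxymethyl group. Kowalski homologation of commercial ethyl (tert-butyldimethylsiloxy)acetate under the protocol of step 3, with silylation by 5, should give tert-butyldimethyl{[3-(triisopropylsiloxy)prop-2-yn-1-yl]oxy}silane F1. Heating F1 with 10 in toluene should give methyl (3S)-3-[3-[(tert-butyldimethylsiloxy)methyl]-2-hydroxy-5-(3-methylbut-2-en-1-yl)-4,6-bis(triisopropylsiloxy)phenyl]hexanoate F2, the substituted alkyne carbon again becoming C4a. AcOH–THF–H2O should remove the primary alkyl silyl ether while the aryl silyl ethers stay, giving hydroxymethylphenol 19, and MnO2 oxidation returns to the route at aldehyde 20; steps 5 and 7 are then not needed.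

2. Step 5. Silylation of the unhindered parent ynolate may go to carbon (silylketene) instead of oxygen, and the volatile, acid-sensitive product may be lost on isolation from benzonitrile. The fallback sets out from silyl triflate 5 and builds the triple bond after the O–Si bond, in the way ethoxyethyne is made from ethyl vinyl ether. Cleavage of THF with n-BuLi gives lithium ethenolate F3, which 5 silylates to (ethenyloxy)triisopropylsilane F4. Br2 at −78 °C gives (1,2-dibromoethoxy)triisopropylsilane F5, which is not isolated and loses HBr with Et3N to [(2-bromoethenyl)oxy]triisopropylsilane F6. LiN(i-Pr)2 (2 equiv) at −78 °C eliminates HBr to lithium (triisopropylsiloxy)ethynide F7, and cold aqueous quench returns to the route at 13.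

3. Step 9. Facial control at C2 may be poor if uncatalysed background closure competes or if the C8 side-chain stereocentre opposes the catalyst, leaving C2 epimers that the later steps cannot correct. The fallback sets out from aldehyde 20 and takes C2 from the chiral pool. Mitsunobu etherification of the C8a phenol with (R)-but-3-en-2-ol (PPh3, diisopropyl azodicarboxylate, inversion) should give methyl (3S)-3-[2-[(2S)-but-3-en-2-yloxy]-3-formyl-5-(3-methylbut-2-en-1-yl)-4,6-bis(triisopropylsiloxy)phenyl]hexanoate F8. N-heterocyclic-carbene-catalysed intramolecular hydroacylation of the unactivated alkene (thiazolium precatalyst, DBU, 1,4-dioxane, 120 °C) then forms C4–C3 and closes the pyranone with C2 fixed as S. The product comes back to the route as 24 mixed with its C3 epimer 25, and step 10 converges the mixture to 25.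

**Further compounds**

F1 | step 6 | tert-butyldimethyl{[3-(triisopropylsiloxy)prop-2-yn-1-yl]oxy}silane | CC(C)(C)[Si](C)(C)OCC#CO[Si](C(C)C)(C(C)C)C(C)C
F2 | step 6 | methyl (3S)-3-[3-[(tert-butyldimethylsiloxy)methyl]-2-hydroxy-5-(3-methylbut-2-en-1-yl)-4,6-bis(triisopropylsiloxy)phenyl]hexanoate | CCC[C@@H](CC(=O)OC)c1c(O)c(CO[Si](C)(C)C(C)(C)C)c(O[Si](C(C)C)(C(C)C)C(C)C)c(CC=C(C)C)c1O[Si](C(C)C)(C(C)C)C(C)C
F3 | step 5 | lithium ethenolate | C=C[O-].[Li+]
F4 | step 5 | (ethenyloxy)triisopropylsilane | C=CO[Si](C(C)C)(C(C)C)C(C)C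
F5 | step 5 | (1,2-dibromoethoxy)triisopropylsilane | BrCC(Br)O[Si](C(C)C)(C(C)C)C(C)C
F6 | step 5 | [(2-bromoethenyl)oxy]triisopropylsilane (E/Z mixture) | BrC=CO[Si](C(C)C)(C(C)C)C(C)C
F7 | step 5 | lithium (triisopropylsiloxy)ethynide | [Li]C#CO[Si](C(C)C)(C(C)C)C(C)C
F8 | step 9 | methyl (3S)-3-[2-[(2S)-but-3-en-2-yloxy]-3-formyl-5-(3-methylbut-2-en-1-yl)-4,6-bis(triisopropylsiloxy)phenyl]hexanoate | CCC[C@@H](CC(=O)OC)c1c(O[C@@H](C)C=C)c(C=O)c(O[Si](C(C)C)(C(C)C)C(C)C)c(CC=C(C)C)c1O[Si](C(C)C)(C(C)C)C(C)C
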